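## Retrosynthetic overview
1. Target 30 comes from bicycle 21 by functional-group changes only. These are C2 C=O → OAc; ring-A enol silane → Δ13-enone → 13α,14α-epoxide → 12β-OH; and Δ5 → 6-OH/5(16)-ene (Schenck ene) → 6-Cl (SN2).
2. 21 comes from acyclic 20 by one macrocyclising intramolecular Diels–Alder reaction. Bonds C1–C10 and C13–C14 form, so the cyclohexene and the ten-membered carbocycle close together.
3. 20 comes from enal 13 and chloromethyl isopropenyl ketone 16. A reagent-controlled syn-aldol followed by Darzens closure makes C3–C4 and the cis-oxirane.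
4. 13 comes from diacetone-D-glucose, with sugar C2/C3/C4 becoming C7/C8/C9. A propionate aldol at the 3-ulose sets C8 and C17, and two Wittig reactions at sugar C5 and C1 make C10=C11 and C5=C6.
5. Ring order: γ-lactone (step 6) → 3,4-oxirane (step 9) → six- and ten-membered carbocycles together (step 11) → 13,14-oxirane (step 16).

Numbering: briarane numbering is used throughout. C1 is the quaternary fusion carbon, C2–C9 the tether (ten-membered ring), C10–C14 the rest of the six-membered ring, C15/C16/C18/C20 the methyls on C1/C5/C17/C11, and C17–C19 the lactone carbons; α is the face of H-10 and β the face of C15.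

Assumption: (−)-Ipc2BOTf [from (+)-α-pinene], IBX, Zn(BH4)2 solution and LDA are taken as stock reagents, and lactol 9 is an anomeric mixture, so its hemiacetal carbon is drawn without configuration.

## Route

Step 1
Reactants: 1 diacetone-D-glucose (1,2:5,6-di-O-isopropylidene-α-D-glucofuranose)
Product: 2 1,2:5,6-di-O-isopropylidene-α-D-ribo-hexofuranos-3-ulose
Conditions: TEMPO (cat.), KBr (cat.), NaOCl, NaHCO3, CH2Cl2/H2O, 0 °C; toluene azeotrope
Reagents that add atoms: none
Why: TEMPO/hypochlorite (Anelli) oxidation of the only free hydroxyl gives the 3-ulose; no stereocentre is created, and sugar C2/C4 (future C7/C9) are held in the cis-fused bicycle.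

Step 2
Reactants: 2 the 3-ulose; 3 methyl propionate
Product: 5 methyl (2R)-2-(1,2:5,6-di-O-isopropylidene-α-D-allofuranos-3-C-yl)propanoate, via lithium enolate 4 (not isolated)
Conditions: LDA, THF/DMPU, −78 °C, 3; then 2, −78 °C; AcOH quench
Reagents that add atoms: none
Why: In this lithium ester-enolate aldol addition to a ketone, the Z(O)-enolate can reach the carbonyl only from the convex β face opposite the 1,2-acetonide (sets C8, allo, OH α), and the closed transition state with H-17 over the furanose ring and the small methyl next to the bulky C4 side chain sets C17 (R).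

Step 3
Reactants: 5 the branched allofuranose ester
Product: 6 methyl (2R)-2-(1,2-O-isopropylidene-α-D-ribo-pentodialdo-1,4-furanos-3-C-yl)propanoate (C10 aldehyde)
Conditions: H5IO6, EtOAc, rt
Reagents that add atoms: none
Why: Periodic acid hydrolyses the more labile terminal acetonide and cleaves the freed glycol in the same pot (Malaprade cleavage), leaving the 1,2-acetonide, tertiary alcohol, ester and all stereocentres untouched.

Step 4
Reactants: 6 the C10 aldehyde; 7 3-(triphenylphosphoranylidene)butan-2-one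
Product: 8 furanose (E)-enone (6 with CHO replaced by (E)-CH=C(CH3)C(O)CH3; C10=C11)
Conditions: PhMe, 80 °C
Reagents that add atoms: none
Why: Wittig olefination with a stabilised α-branched keto ylide is E-selective (C9 cis to C20), and the neutral conditions avoid epimerisation at C9.

Step 5
Reactants: 8 the furanose enone
Product: 9 lactol (8 without the 1,2-acetonide; free anomeric OH α/β and free C7-OH)
Conditions: TFA/H2O 4:1, 0 °C → rt
Reagents that add atoms: water, O
Why: Acid-catalysed acetal hydrolysis unmasks the latent C6 aldehyde and the C7 hydroxyl while O9 stays tied up as the furanose ring oxygen; no stereocentre of the target is touched.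

Step 6
Reactants: 9 the lactol; 10 2-(triphenylphosphoranylidene)propanal
Product: 12 (5E,10E)-enal γ-lactone with free 8-OH and 9-OH [OHC(C4)–C5(Me)=C6–C7(O-lactone)–C8(OH)–C9(OH)–C10=C11(Me)–C12(O)–C13], via triol ester 11 (not isolated)
Conditions: PhMe, 70 °C; then CSA (cat.), rt
Reagents that add atoms: none
Why: Wittig olefination of the ring-opened lactol with the stabilised formyl ylide gives the (E)-C5=C6 enal, and acid-equilibrated lactonisation settles on the O7 γ-lactone because only there is C18 trans to the large C8 substituent (in the O9 lactone it would be cis to the C7 chain).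

Step 7
Reactants: 12 the enal lactone
Product: 13 9-O-acetyl enal lactone
Conditions: Ac2O, pyridine, DMAP (cat.), CH2Cl2, 0 °C
Reagents that add atoms: acetic anhydride, CC(=O)OC(C)=O
Why: DMAP-catalysed acetylation of the only secondary alcohol locks the lactone regiochemistry and installs the C9 acetate; the hindered tertiary 8-OH does not react.

Step 8
Reactants: 14 2-chloro-N-methoxy-N-methylacetamide; 15 isopropenylmagnesium bromide
Product: 16 1-chloro-3-methylbut-3-en-2-one
Conditions: THF, −78 → −20 °C; 1 M HCl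
Reagents that add atoms: none
Why: In this Weinreb ketone synthesis the chelated tetrahedral adduct stops at mono-addition and the C–Cl bond survives at low temperature; no stereocentre is formed.

Step 9
Reactants: 13 the 9-O-acetyl enal; 16 the chloro enone
Product: 19 cis-3,4-epoxy isopropenyl ketone (13 with CHO replaced by cis-oxirane–C(O)–C(CH3)=CH2), via boron enolate 17 (not isolated), via syn-chlorohydrin 18 (not isolated)
Conditions: 16, (−)-Ipc2BOTf, i-Pr2NEt, CH2Cl2, −78 °C; 13, −78 → −20 °C; H2O2, pH 7 buffer, MeOH, 0 °C; crude, DBU, CH2Cl2, 0 °C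
Reagents that add atoms: none
Why: In the Ipc-boron (Paterson-type) syn-aldol the (Z)-chloro enolate attacks the Si face of the enal under reagent control (sets C4 R and the syn C3 chloride), and Darzens-type closure with inversion at C3 gives the cis-epoxide (3R,4R).

Step 10
Reactants: 19 the epoxy enone
Product: 20 2-silyloxydiene (C13H2=C12(OTBS)–C11(Me)=C10H–) carrying the isopropenyl ketone at the other chain end
Conditions: TBSOTf (1.2 equiv), Et3N, CH2Cl2, −78 °C
Reagents that add atoms: tert-butyldimethylsilyl triflate, CC(C)(C)[Si](C)(C)OS(=O)(=O)C(F)(F)F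
Why: Soft enolisation (silyl triflate/amine) acts on the only enolisable ketone, the C12 methyl ketone, because the C2 ketone has no usable α-H and the lactone, acetate and crowded tertiary OH are too slow at −78 °C; no stereocentre is formed.

Step 11
Reactants: 20 the silyloxydiene/isopropenyl ketone
Product: 21 trans-fused bicyclo[8.4.0] adduct (2-oxo; 3,4-cis-epoxide; 5E-ene; 7,8-lactone; 9-OAc; Δ11-12-OTBS enol ether; C15 β; H-10 α)
Conditions: PhMe (0.5 mM), BHT, 130 °C, sealed tube
Reagents that add atoms: none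
Why: Proposed new method: this is a thermal type-1 intramolecular Diels–Alder reaction across an eight-atom tether that forms C13–C14 and C1–C10, and so the six- and ten-membered rings, at once, in which regiochemistry is matched (the enol-ether carbon C13 bonds to the enone β-carbon C14, "para" to OTBS and "ortho" to the C10 alkyl), the tether is pre-bent by the cis-oxirane, E-alkene and lactone, the α-methyl enone reacts with its carbonyl (the tether) exo to give the trans fusion (C15 cis to C9), and A1,3 strain (C9–H eclipsing C20) puts C8 on the diene face that is attacked so that C9 sets C10 (S) and C1 (S), the closest known reaction type being the macrocyclising IMDA that closes 11- to 14-membered carbocycles together with a cyclohexene (cytochalasan-type).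

Step 12
Reactants: 21 the Diels–Alder adduct
Product: 22 (2S)-alcohol of 21
Conditions: Zn(BH4)2, Et2O, −30 °C; aq. NH4Cl
Reagents that add atoms: none
Why: In this chelation-controlled zinc borohydride reduction of an α,β-epoxy ketone, Zn bridges the C=O and the oxirane O and hydride enters from the side away from C4, giving the erythro epoxy alcohol (2S); the enol silane, lactone and acetate are inert.

Step 13
Reactants: 22 the C2 alcohol
Product: 23 2,9-diacetate
Conditions: Ac2O, DMAP, pyridine, rt
Reagents that add atoms: acetic anhydride, CC(=O)OC(C)=O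
Why: DMAP-catalysed acetylation of the only secondary alcohol proceeds with retention at C2, and the tertiary 8-OH and the TBS enol ether survive.

Step 14
Reactants: 23 the diacetate enol silane
Product: 24 12-ketone with H-11 α and C20 β (11R)
Conditions: TBAF/AcOH (1:1.2), THF, −78 → −40 °C
Reagents that add atoms: none
Why: In this fluoride desilylation with kinetic (Zimmerman-type) C-protonation of the enolate, A1,2 strain holds the C9 branch pseudoaxial on the β face, so the proton is delivered axially from the α face (11R), and the cold buffered medium prevents re-enolisation.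

Step 15
Reactants: 24 the 12-ketone
Product: 25 Δ13-en-12-one
Conditions: IBX·4-methoxypyridine N-oxide, DMSO, 25 °C
Reagents that add atoms: none
Why: IBX-mediated ketone dehydrogenation runs through the less hindered C13 enol (C11–H is tertiary and flanked by C10), as in the Δ1-dehydrogenation of 3-keto terpenoids, and leaves C11, the acetates and the epoxide alone.

Step 16
Reactants: 25 the enone
Product: 26 13α,14α-epoxy-12-ketone
Conditions: t-BuOOH (decane), DBU, CH2Cl2, 0 °C
Reagents that add atoms: tert-butyl hydroperoxide, CC(C)(C)OO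
Why: In this Weitz–Scheffer nucleophilic epoxidation t-BuOO− adds axially to C14 anti to the angular C15 methyl (as in the 1α,2α-epoxidation of Δ1-3-keto steroids), setting 13R,14R, and the isolated Δ5 alkene is inert to the nucleophilic oxidant.

Step 17
Reactants: 26 the epoxy ketone
Product: 28 (6R)-6-hydroxy-5(16)-ene, via 6-hydroperoxide 27 (not isolated)
Conditions: O2, TPP (cat.), hν, CH2Cl2, −10 °C; then PPh3
Reagents that add atoms: oxygen, O=O
Why: In this Schenck ene reaction the inner face of Δ5 in the E-cyclodecene is blocked by the ring and H-7 lies in the alkene plane (A1,3), so 1O2 bonds to C6 from the outer face (syn to O7, as in peripheral attack on germacranolides) and can only take H from C16, giving the exomethylene and the 6R-OOH, which PPh3 reduces in situ.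

Step 18
Reactants: 28 the allylic alcohol
Product: 29 (6S)-6-chloro-5(16)-ene 12-ketone
Conditions: PPh3, Cl3CC(O)CCl3, CH2Cl2, −20 → 0 °C
Reagents that add atoms: hexachloroacetone, ClC(Cl)(Cl)C(=O)C(Cl)(Cl)Cl
Why: Appel-type chlorination with PPh3/hexachloroacetone converts secondary allylic alcohols into unrearranged chlorides by SN2 with inversion (6R-OH → 6S-Cl), and the tertiary 8-OH is not activated.

Step 19
Reactants: 29 the chloro ketone
Product: 30 target CNP0141778.2
Conditions: NaBH4, CeCl3·7H2O, MeOH, −78 °C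
Reagents that add atoms: none
Why: In this Luche 1,2-reduction hydride attacks from the α face because the β face is screened by the C20 and C15 methyls, giving the 12β (12R) alcohol trans to the epoxide, and the chloride, epoxides, acetates and lactone survive at −78 °C.

## Compound list
1 | 1,2:5,6-di-O-isopropylidene-α-D-glucofuranose | CC1(C)OC[C@@H](O1)[C@H]2O[C@@H]3OC(C)(C)O[C@@H]3[C@H]2O | starting material
2 | 1,2:5,6-di-O-isopropylidene-α-D-ribo-hexofuranos-3-ulose | CC1(C)OC[C@@H](O1)[C@H]2O[C@@H]3OC(C)(C)O[C@@H]3C2=O | intermediate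
3 | methyl propionate | CCC(=O)OC | starting material
4 | lithium Z(O)-enolate of methyl propionate (CH3 cis to OLi) | C/C=C(\[O-])OC.[Li+] | intermediate
5 | methyl (2R)-2-(1,2:5,6-di-O-isopropylidene-α-D-allofuranos-3-C-yl)propanoate | CC1(C)OC[C@@H](O1)[C@H]2O[C@@H]3OC(C)(C)O[C@@H]3[C@@]2(O)[C@@H](C)C(=O)OC | intermediate
6 | methyl (2R)-2-(1,2-O-isopropylidene-α-D-ribo-pentodialdo-1,4-furanos-3-C-yl)propanoate | O=C[C@H]1O[C@@H]2OC(C)(C)O[C@@H]2[C@@]1(O)[C@@H](C)C(=O)OC | intermediate
7 | 3-(triphenylphosphoranylidene)butan-2-one | CC(=O)C(C)=P(c1ccccc1)(c1ccccc1)c1ccccc1 | starting material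
8 | furanose (E)-enone, 1,2-acetonide | CC(=O)/C(C)=C/[C@H]1O[C@@H]2OC(C)(C)O[C@@H]2[C@@]1(O)[C@@H](C)C(=O)OC | intermediate
9 | lactol (anomeric mixture) | CC(=O)/C(C)=C/[C@H]1OC(O)[C@H](O)[C@@]1(O)[C@@H](C)C(=O)OC | intermediate
10 | 2-(triphenylphosphoranylidene)propanal | CC(C=O)=P(c1ccccc1)(c1ccccc1)c1ccccc1 | starting material
11 | open-chain (5E,10E)-7,8,9-triol methyl ester | CC(=O)/C(C)=C/[C@@H](O)[C@](O)([C@@H](C)C(=O)OC)[C@@H](O)/C=C(C)/C=O | intermediate
12 | (5E,10E)-enal γ-lactone, free 8-OH and 9-OH | CC(=O)/C(C)=C/[C@@H](O)[C@]1(O)[C@@H](C)C(=O)O[C@H]1/C=C(C)/C=O | intermediate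
13 | 9-O-acetyl enal γ-lactone | CC(=O)/C(C)=C/[C@@H](OC(C)=O)[C@]1(O)[C@@H](C)C(=O)O[C@H]1/C=C(C)/C=O | intermediate
14 | 2-chloro-N-methoxy-N-methylacetamide | CON(C)C(=O)CCl | starting material
15 | isopropenylmagnesium bromide | CC(=C)[Mg]Br | starting material
16 | 1-chloro-3-methylbut-3-en-2-one | C=C(C)C(=O)CCl | intermediate
17 | (Z)-diisopinocampheylboron enolate of 16 | Cl/C=C(\OB([C@@H]1C[C@@H]2C[C@@H](C2(C)C)[C@H]1C)[C@@H]1C[C@@H]2C[C@@H](C2(C)C)[C@H]1C)C(C)=C | intermediate
18 | syn-3-chloro-4-hydroxy ketone | CC(=O)/C(C)=C/[C@@H](OC(C)=O)[C@]1(O)[C@@H](C)C(=O)O[C@H]1/C=C(C)/[C@@H](O)[C@H](Cl)C(=O)C(C)=C | intermediate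
19 | cis-(3R,4R)-epoxy isopropenyl ketone | CC(=O)/C(C)=C/[C@@H](OC(C)=O)[C@]1(O)[C@@H](C)C(=O)O[C@H]1/C=C(C)/[C@H]2O[C@H]2C(=O)C(C)=C | intermediate
20 | 12-OTBS 2-silyloxydiene (Diels–Alder precursor) | C=C(O[Si](C)(C)C(C)(C)C)/C(C)=C/[C@@H](OC(C)=O)[C@]1(O)[C@@H](C)C(=O)O[C@H]1/C=C(C)/[C@H]2O[C@H]2C(=O)C(C)=C | intermediate
21 | trans-fused 6/10 adduct, 2-ketone, Δ11 enol silane, 5E | C/C1=C\[C@@H]2OC(=O)[C@H](C)[C@@]2(O)[C@H](OC(C)=O)[C@H]3C(C)=C(O[Si](C)(C)C(C)(C)C)CC[C@]3(C)C(=O)[C@@H]4O[C@@H]41 | intermediate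
22 | (2S)-alcohol | C/C1=C\[C@@H]2OC(=O)[C@H](C)[C@@]2(O)[C@H](OC(C)=O)[C@H]3C(C)=C(O[Si](C)(C)C(C)(C)C)CC[C@]3(C)[C@H](O)[C@@H]4O[C@@H]41 | intermediate
23 | 2,9-diacetate enol silane | C/C1=C\[C@@H]2OC(=O)[C@H](C)[C@@]2(O)[C@H](OC(C)=O)[C@H]3C(C)=C(O[Si](C)(C)C(C)(C)C)CC[C@]3(C)[C@H](OC(C)=O)[C@@H]4O[C@@H]41 | intermediate
24 | (11R)-12-ketone | C/C1=C\[C@@H]2OC(=O)[C@H](C)[C@@]2(O)[C@H](OC(C)=O)[C@H]3[C@@H](C)C(=O)CC[C@]3(C)[C@H](OC(C)=O)[C@@H]4O[C@@H]41 | intermediate
25 | Δ13-en-12-one | C/C1=C\[C@@H]2OC(=O)[C@H](C)[C@@]2(O)[C@H](OC(C)=O)[C@H]3[C@@H](C)C(=O)C=C[C@]3(C)[C@H](OC(C)=O)[C@@H]4O[C@@H]41 | intermediate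
26 | 13α,14α-epoxy-12-ketone, 5E-ene | C/C1=C\[C@@H]2OC(=O)[C@H](C)[C@@]2(O)[C@H](OC(C)=O)[C@H]3[C@@H](C)C(=O)[C@@H]5O[C@@H]5[C@]3(C)[C@H](OC(C)=O)[C@@H]4O[C@@H]41 | intermediate
27 | (6R)-6-hydroperoxy-5(16)-ene | C=C1[C@H]2O[C@H]2[C@@H](OC(C)=O)[C@]2(C)[C@H]([C@@H](C)C(=O)[C@@H]3O[C@@H]32)[C@@H](OC(C)=O)[C@]2(O)[C@@H](C)C(=O)O[C@H]2[C@@H]1OO | intermediate
28 | (6R)-6-hydroxy-5(16)-ene | C=C1[C@H]2O[C@H]2[C@@H](OC(C)=O)[C@]2(C)[C@H]([C@@H](C)C(=O)[C@@H]3O[C@@H]32)[C@@H](OC(C)=O)[C@]2(O)[C@@H](C)C(=O)O[C@H]2[C@@H]1O | intermediate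
29 | (6S)-6-chloro-5(16)-ene 12-ketone | C=C1[C@H]2O[C@H]2[C@@H](OC(C)=O)[C@]2(C)[C@H]([C@@H](C)C(=O)[C@@H]3O[C@@H]32)[C@@H](OC(C)=O)[C@]2(O)[C@@H](C)C(=O)O[C@H]2[C@H]1Cl | intermediate
30 | CNP0141778.2 (1R,2S,3R,4R,6S,7R,8R,9R,10S,11R,12R,13S,14R,17R) | C=C1[C@H]2O[C@H]2[C@@H](OC(C)=O)[C@]2(C)[C@H]([C@@H](C)[C@@H](O)[C@@H]3O[C@@H]32)[C@@H](OC(C)=O)[C@]2(O)[C@@H](C)C(=O)O[C@H]2[C@H]1Cl | target

## Step count and weakest steps
Total step count: 19. Longest linear sequence: 18 (steps 1–7 and 9–19; step 8 is the side branch).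

**Step 11.** Closing a ten-membered ring in the cycloaddition may lose out to oligomerisation or hetero-Diels–Alder pathways.

**Step 14.** Protonation may come from the β face, or the ketone may epimerise to the 11-epimer. The fallback sets out from 23. Saegusa–Ito oxidation with Pd(OAc)2 in DMSO gives the 11(20)-methylene 12-ketone F1. Homogeneous hydrogenation (H2, RhCl(PPh3)3) then adds to the unhindered exocyclic alkene from the open α face. This sets H-11α by syn addition instead of protonation, spares the trisubstituted Δ5 alkene, and rejoins the route at 24.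

**Step 18.** SN2′ attack giving the C16 chloride, or failure of the hindered displacement, are the likely problems. The fallback sets out from 26 and skips the ene reaction. mCPBA epoxidises Δ5 from the same outer face to give the 5,6-epoxide F2. A chloride source (Li2CuCl4) opens it at the secondary C6 with inversion to give the 6-chloro-5-hydroxy compound F3. Burgess dehydration of the tertiary alcohol toward C16 gives the exomethylene, and the route is rejoined at 29.

## Further compounds
F1 | step 14 | 11(20)-methylene 12-ketone | C/C1=C\[C@@H]2OC(=O)[C@H](C)[C@@]2(O)[C@H](OC(C)=O)[C@H]3C(=C)C(=O)CC[C@]3(C)[C@H](OC(C)=O)[C@@H]4O[C@@H]41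
F2 | step 18 | 5,6-epoxide | C[C@]15[C@H]2O[C@H]2[C@@H](OC(C)=O)[C@]2(C)[C@H]([C@@H](C)C(=O)[C@@H]3O[C@@H]32)[C@@H](OC(C)=O)[C@]2(O)[C@@H](C)C(=O)O[C@H]2[C@@H]1O5
F3 | step 18 | 6-chloro-5-hydroxy compound | C[C@]1(O)[C@H]2O[C@H]2[C@@H](OC(C)=O)[C@]2(C)[C@H]([C@@H](C)C(=O)[C@@H]3O[C@@H]32)[C@@H](OC(C)=O)[C@]2(O)[C@@H](C)C(=O)O[C@H]2[C@H]1Cl
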